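**Retrosynthetic overview**
- The oxirane is closed last (inversion at a secondary mesylate by the neighbouring tertiary alkoxide), after the linoleate is placed on the only primary hydroxyl of an indole tetraol.
- The indole is made by a Fischer indolisation ([3,3]-sigmatropic formation of the C3–C3a bond) between a para-substituted arylhydrazine and a γ-lactol that already carries the C3 side-chain stereocentre.
- The arylhydrazine comes from an aryl chloride diol, itself from 4-chlorophenylmagnesium bromide, methyl (R)-glycidate and MeMgBr; the oxirane stereocentre is bought with the glycidate.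
- The lactol comes from a γ-lactone made by an Ireland–Claisen rearrangement of an allylic acetate (1,3-chirality transfer from (S)-but-3-yn-2-ol, extended with acetone); the propenyl group is then cut down to CH2OH.
- Order of ring formation: γ-lactone (temporary), then the pyrrole ring of the indole, then the oxirane.

Assumption: (S)-but-3-yn-2-ol, methyl (R)-oxirane-2-carboxylate and (4-chlorophenyl)magnesium bromide solution are taken as purchasable, the first two in enantiopure form.

**Route**

Step 1
Reactants: 1 (S)-but-3-yn-2-ol; 2 acetone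
Product: 4 (S,E)-2-methylhex-3-ene-2,5-diol, via ynediol dialkoxide 3 (not isolated)
Conditions: n-BuLi (2.1 equiv), THF, −78 to 0 °C; 2, −78 °C to rt; then NaAlH2(OCH2CH2OMe)2 (3 equiv), 0 °C to rt; Na2SO4·10H2O quench
Reagents that add atoms: none
Why: The O,C-dilithio derivative of 1 adds through carbon to acetone (acetylide 1,2-addition) and the propargylic dialkoxide then directs trans-hydroalumination of the alkyne, so protonolysis gives only the E-alkene while the purchased carbinol stereocentre is untouched.

Step 2
Reactants: 4 (S,E)-2-methylhex-3-ene-2,5-diol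
Product: 5 (S,E)-5-hydroxy-5-methylhex-3-en-2-yl acetate
Conditions: Ac2O (1.1 equiv), Et3N, DMAP (5 mol %), CH2Cl2, 0 °C
Reagents that add atoms: acetic anhydride, CC(=O)OC(C)=O
Why: DMAP-catalysed acylation is much faster at the secondary than at the tertiary hydroxyl, so only the allylic ester needed for the rearrangement forms and the stereocentre is unchanged (chemoselective esterification).

Step 3
Reactants: 5 (S,E)-5-hydroxy-5-methylhex-3-en-2-yl acetate
Product: 9 (S)-5,5-dimethyl-4-[(E)-prop-1-en-1-yl]dihydrofuran-2(3H)-one, via silyl ketene acetal 6 (not isolated), via silyl ester 7 (not isolated), via hydroxy acid 8 (not isolated)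
Conditions: Me3SiCl (3.5 equiv), Et3N, THF; LiN(i-Pr)2 (2.4 equiv), −78 °C, then warm to 55 °C; then 1 M HCl, rt
Reagents that add atoms: none
Why: In this Ireland–Claisen [3,3]-sigmatropic rearrangement the silyl ketene acetal reorganises through a chair transition state with the methyl group equatorial, so the new C–C bond forms on the alkene face from which the C–O bond leaves, which transfers the (S)-carbinol configuration to the new (S) carbon stereocentre and gives the E-propenyl group, and the acid work-up removes silicon and closes the γ-lactone on the tertiary hydroxyl.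

Step 4
Reactants: 9 (S)-5,5-dimethyl-4-[(E)-prop-1-en-1-yl]dihydrofuran-2(3H)-one
Product: 12 (S)-4-(hydroxymethyl)-5,5-dimethyldihydrofuran-2(3H)-one, via ozonide 10 (not isolated), via aldehyde 11 (not isolated)
Conditions: O3, CH2Cl2, −78 °C; then NaBH4, MeOH, −78 to 0 °C
Reagents that add atoms: ozone, [O-][O+]=O
Why: Ozonolysis of the only C=C bond followed by borohydride reduction in the same flask turns the propenyl group into CH2OH, the transient α-branched aldehyde being reduced before it can enolise and the lactone surviving at 0 °C, so the stereocentre is retained.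

Step 5
Reactants: 12 (S)-4-(hydroxymethyl)-5,5-dimethyldihydrofuran-2(3H)-one
Product: 13 (4S)-4-(hydroxymethyl)-5,5-dimethyltetrahydrofuran-2-ol
Conditions: i-Bu2AlH (2.3 equiv), CH2Cl2, −78 °C; Na2SO4·10H2O quench
Reagents that add atoms: none
Why: Partial reduction of a γ-lactone with i-Bu2AlH at −78 °C stops at the aluminium hemiacetal and gives the lactol (a masked γ-hydroxy aldehyde) on work-up, with the stereocentre untouched.

Step 6
Reactants: 14 (4-chlorophenyl)magnesium bromide; 15 methyl (R)-oxirane-2-carboxylate
Product: 17 (R)-1-(4-chlorophenyl)-3-methylbutane-2,3-diol, via hydroxy ester 16 (not isolated)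
Conditions: CuI (10 mol %), THF–Et2O, −40 °C; then MeMgBr (4 equiv), −40 to 0 °C; aq. NH4Cl
Reagents that add atoms: methylmagnesium bromide, C[Mg]Br
Why: CuI-catalysed SN2 opening of the glycidic ester by the arylmagnesium reagent occurs at the unsubstituted C3, so the purchased C2 stereocentre is carried over unchanged, and double 1,2-addition of MeMgBr to the ester then gives the tertiary carbinol.

Step 7
Reactants: 17 (R)-1-(4-chlorophenyl)-3-methylbutane-2,3-diol
Product: 18 (R)-1-(4-hydrazinylphenyl)-3-methylbutane-2,3-diol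
Conditions: N2H4·H2O (3 equiv), [Pd(cinnamyl)Cl]2 (2.5 mol %), Mor-DalPhos (7.5 mol %), NaOtBu (3.5 equiv), 1,4-dioxane, 65 °C; used crude
Reagents that add atoms: hydrazine hydrate, NN.O
Why: Palladium-catalysed C–N cross-coupling of the aryl chloride with hydrazine (Buchwald–Hartwig type) is held at mono-arylation by the bulky P,N-ligand and does not touch the diol or its stereocentre.

Step 8
Reactants: 13 (4S)-4-(hydroxymethyl)-5,5-dimethyltetrahydrofuran-2-ol; 18 (R)-1-(4-hydrazinylphenyl)-3-methylbutane-2,3-diol
Product: 20 (2S)-2-{5-[(2R)-2,3-dihydroxy-3-methylbutyl]-1H-indol-3-yl}-3-methylbutane-1,3-diol, via arylhydrazone 19 (not isolated)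
Conditions: EtOH, rt; then AcOH–H2O (1:1), 75 °C, under Ar
Reagents that add atoms: none
Why: In this Fischer indole synthesis the lactol condenses to the arylhydrazone, whose ene-hydrazine tautomer undergoes the [3,3]-sigmatropic rearrangement that forms the C3–C3a bond before cyclisation and loss of NH3, the para-substituted hydrazine can give only the 5-substituted indole, and the weak aqueous acid spares both tertiary carbinols and both stereocentres (the side-chain centre is not enolisable because it sits next to, not on, the carbon that becomes C3).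

Step 9
Reactants: 20 (2S)-2-{5-[(2R)-2,3-dihydroxy-3-methylbutyl]-1H-indol-3-yl}-3-methylbutane-1,3-diol; 21 (9Z,12Z)-octadeca-9,12-dienoic acid
Product: 22 (2S)-2-{5-[(2R)-2,3-dihydroxy-3-methylbutyl]-1H-indol-3-yl}-3-hydroxy-3-methylbutyl (9Z,12Z)-octadeca-9,12-dienoate
Conditions: DCC (1.05 equiv), DMAP (0.1 equiv), CH2Cl2, −20 to 0 °C
Reagents that add atoms: none
Why: Steglich esterification with one equivalent of acid at low temperature acylates the single primary hydroxyl much faster than the hindered secondary one, while the tertiary hydroxyls and the indole N–H do not react.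

Step 10
Reactants: 22 (2S)-2-{5-[(2R)-2,3-dihydroxy-3-methylbutyl]-1H-indol-3-yl}-3-hydroxy-3-methylbutyl (9Z,12Z)-octadeca-9,12-dienoate
Product: 24 (2S)-2-(5-{[(2S)-3,3-dimethyloxiran-2-yl]methyl}-1H-indol-3-yl)-3-hydroxy-3-methylbutyl (9Z,12Z)-octadeca-9,12-dienoate, via mesylate 23 (not isolated)
Conditions: MsCl (1.3 equiv), pyridine, CH2Cl2, 0 °C; then DBU (5 equiv), rt; chromatography on Et3N-deactivated silica
Reagents that add atoms: none
Why: Sulfonylation of the only reactive (secondary) hydroxyl and intramolecular Williamson displacement (3-exo-tet SN2) by the neighbouring tertiary alkoxide closes the oxirane with inversion, so the (R)-carbinol becomes the (S)-epoxide, and the non-nucleophilic base spares the linoleate ester.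

**Compound list**

1 | (S)-but-3-yn-2-ol | C[C@H](O)C#C | starting material
2 | acetone | CC(C)=O | starting material
3 | (S)-2-methylhex-3-yne-2,5-diol (present as its dilithium alkoxide) | C[C@H](O)C#CC(C)(C)O | intermediate (not isolated)
4 | (S,E)-2-methylhex-3-ene-2,5-diol | C[C@H](O)/C=C/C(C)(C)O | intermediate
5 | (S,E)-5-hydroxy-5-methylhex-3-en-2-yl acetate | C[C@H](OC(C)=O)/C=C/C(C)(C)O | intermediate
6 | (S,E)-trimethyl[(1-{[5-methyl-5-(trimethylsilyloxy)hex-3-en-2-yl]oxy}ethenyl)oxy]silane | C=C(O[Si](C)(C)C)O[C@@H](C)/C=C/C(C)(C)O[Si](C)(C)C | intermediate (not isolated)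
7 | trimethylsilyl (S,E)-3-[2-(trimethylsilyloxy)propan-2-yl]hex-4-enoate | C/C=C/[C@H](CC(=O)O[Si](C)(C)C)C(C)(C)O[Si](C)(C)C | intermediate (not isolated)
8 | (S,E)-3-(2-hydroxypropan-2-yl)hex-4-enoic acid | C/C=C/[C@H](CC(=O)O)C(C)(C)O | intermediate (not isolated)
9 | (S)-5,5-dimethyl-4-[(E)-prop-1-en-1-yl]dihydrofuran-2(3H)-one | C/C=C/[C@@H]1CC(=O)OC1(C)C | intermediate
10 | (4R)-5,5-dimethyl-4-(5-methyl-1,2,4-trioxolan-3-yl)dihydrofuran-2(3H)-one (ozonide, mixture at the trioxolane carbons; same spatial arrangement as 9, descriptor changes by CIP ranking only) | CC1OOC(O1)[C@@H]1CC(=O)OC1(C)C | intermediate (not isolated)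
11 | (R)-2,2-dimethyl-5-oxotetrahydrofuran-3-carbaldehyde (same spatial arrangement as 9) | O=C[C@@H]1CC(=O)OC1(C)C | intermediate (not isolated)
12 | (S)-4-(hydroxymethyl)-5,5-dimethyldihydrofuran-2(3H)-one | OC[C@@H]1CC(=O)OC1(C)C | intermediate
13 | (4S)-4-(hydroxymethyl)-5,5-dimethyltetrahydrofuran-2-ol (anomer mixture) | OC[C@@H]1CC(O)OC1(C)C | intermediate
14 | (4-chlorophenyl)magnesium bromide | Clc1ccc([Mg]Br)cc1 | starting material
15 | methyl (R)-oxirane-2-carboxylate | COC(=O)[C@H]1CO1 | starting material
16 | methyl (R)-3-(4-chlorophenyl)-2-hydroxypropanoate (present as its bromomagnesium alkoxide) | COC(=O)[C@H](O)Cc1ccc(Cl)cc1 | intermediate (not isolated)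
17 | (R)-1-(4-chlorophenyl)-3-methylbutane-2,3-diol | CC(C)(O)[C@H](O)Cc1ccc(Cl)cc1 | intermediate
18 | (R)-1-(4-hydrazinylphenyl)-3-methylbutane-2,3-diol | CC(C)(O)[C@H](O)Cc1ccc(NN)cc1 | intermediate
19 | (2R)-1-(4-{2-[(3S)-4-hydroxy-3-(hydroxymethyl)-4-methylpentylidene]hydrazinyl}phenyl)-3-methylbutane-2,3-diol | CC(C)(O)[C@H](CO)CC=NNc1ccc(C[C@@H](O)C(C)(C)O)cc1 | intermediate (not isolated)
20 | (2S)-2-{5-[(2R)-2,3-dihydroxy-3-methylbutyl]-1H-indol-3-yl}-3-methylbutane-1,3-diol | OC[C@H](c1c[nH]c2ccc(C[C@@H](O)C(C)(C)O)cc12)C(C)(C)O | intermediate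
21 | (9Z,12Z)-octadeca-9,12-dienoic acid (linoleic acid) | CCCCC/C=C\C/C=C\CCCCCCCC(=O)O | starting material
22 | (2S)-2-{5-[(2R)-2,3-dihydroxy-3-methylbutyl]-1H-indol-3-yl}-3-hydroxy-3-methylbutyl (9Z,12Z)-octadeca-9,12-dienoate | CCCCC/C=C\C/C=C\CCCCCCCC(=O)OC[C@H](c1c[nH]c2ccc(C[C@@H](O)C(C)(C)O)cc12)C(C)(C)O | intermediate
23 | (2S)-3-hydroxy-2-{5-[(2R)-3-hydroxy-3-methyl-2-(methylsulfonyloxy)butyl]-1H-indol-3-yl}-3-methylbutyl (9Z,12Z)-octadeca-9,12-dienoate | CCCCC/C=C\C/C=C\CCCCCCCC(=O)OC[C@H](c1c[nH]c2ccc(C[C@@H](OS(C)(=O)=O)C(C)(C)O)cc12)C(C)(C)O | intermediate (not isolated)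
24 | (2S)-2-(5-{[(2S)-3,3-dimethyloxiran-2-yl]methyl}-1H-indol-3-yl)-3-hydroxy-3-methylbutyl (9Z,12Z)-octadeca-9,12-dienoate | CCCCC/C=C\C/C=C\CCCCCCCC(=O)OC[C@H](c1c[nH]c2ccc(C[C@@H]3OC3(C)C)cc12)C(C)(C)O | target

**Step count and risks**

Total steps: 10. Longest linear sequence: 8 (steps 1, 2, 3, 4, 5, 8, 9, 10); steps 6 and 7 form the second branch.

Three steps most likely to fail:

Step 3 (Ireland–Claisen of a simple acetate beside a free tertiary hydroxyl: C-silylation and ester self-condensation can lower the yield). The fallback sets out from 4, so step 2 is skipped, and uses an orthoester (Johnson) Claisen instead of an ester enolate. Heating 4 with MeC(OEt)3 and catalytic propanoic acid at 140 °C lets the less hindered secondary carbinol exchange and rearrange through the same chair to ethyl (S,E)-3-(2-hydroxypropan-2-yl)hex-4-enoate F1. F1 lactonises in the same pot and the route is rejoined at 9. Any product of rearrangement through the tertiary carbinol would have to be removed by chromatography.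

Step 7 (mono-arylation of hydrazine beside a free diol: reduction of the chloride, diarylation and the air-sensitivity of 18 are the dangers). The fallback sets out from 17 and uses a bench-stable hydrazone as hydrazine surrogate. Coupling with benzophenone hydrazone (Pd(OAc)2, XPhos, NaOtBu, toluene, 90 °C) gives (R)-1-{4-[2-(diphenylmethylidene)hydrazinyl]phenyl}-3-methylbutane-2,3-diol F2. F2 is heated with lactol 13 and TsOH·H2O in aqueous EtOH at 75 °C, so that hydrazone exchange to 19 and indolisation occur in one pot with loss of benzophenone. The route is rejoined at 20, and the reaction must be stopped early because of the stronger acid.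

Step 8 (Fischer indolisation of an unprotected polyol: the weak acid may be too slow, and stronger acid risks elimination or rearrangement at the tertiary carbinols). The fallback sets out from 17 and replaces the hydrazine chemistry by an acid-free palladium annulation. Amination with NH3 in 1,4-dioxane ([Pd(cinnamyl)Cl]2, Mor-DalPhos, NaOtBu, 65 °C) gives (R)-1-(4-aminophenyl)-3-methylbutane-2,3-diol F3. Iodination ortho to nitrogen with N-iodosuccinimide in MeCN at 0 °C gives (R)-1-(4-amino-3-iodophenyl)-3-methylbutane-2,3-diol F4. Heating F4 with lactol 13, Pd(OAc)2 and DABCO in DMF at 85 °C (enamine formation, then intramolecular Heck cyclisation) returns to the route at 20.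

Further compounds
F1 | step 3 | ethyl (S,E)-3-(2-hydroxypropan-2-yl)hex-4-enoate | C/C=C/[C@H](CC(=O)OCC)C(C)(C)O
F2 | step 7 | (R)-1-{4-[2-(diphenylmethylidene)hydrazinyl]phenyl}-3-methylbutane-2,3-diol | CC(C)(O)[C@H](O)Cc1ccc(NN=C(c2ccccc2)c2ccccc2)cc1
F3 | step 8 | (R)-1-(4-aminophenyl)-3-methylbutane-2,3-diol | CC(C)(O)[C@H](O)Cc1ccc(N)cc1
F4 | step 8 | (R)-1-(4-amino-3-iodophenyl)-3-methylbutane-2,3-diol | CC(C)(O)[C@H](O)Cc1ccc(N)c(I)c1
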